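The earlier runs and the new flask stem from a simulated flask for substances that don't exist; the scatter is artificial.

**Early and late.** At 30.0 min the delta run holds less electrophile than the theta run, 26.0 % against 31.5 %, yet at 2.50 min they read 74.5 % and 73.5 %. So in these runs [free base] shows late, not at the start.

| setting | theta | beta | delta | Thursday's | Saturday's |
|---|---|---|---|---|---|
| electrophile | 0.11 M | 0.11 M | 0.11 M | 0.11 M | 0.11 M |
| nucleophile | 0.132 M | 0.132 M | 0.132 M | 0.132 M | 0.132 M |
| free base | 0.031 M | 0.046 M | 0.048 M | 0.0330 M | 0.0660 M |
| protic impurity | 5.5 mM | 5.5 mM | 5.5 mM | 5.50 mM | 5.50 mM |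
| remark | run made earlier | run made earlier | run made earlier |  |  |
| time |  |  |  | 30 min | 30 min |

| run | time / min | electrophile / % | target / % |
|---|---|---|---|
| theta | 2.50 | 73.5 | 25.8 |
| theta | 5.00 | 61.6 | 39.7 |
| theta | 8.00 | 51.8 | 49.5 |
| theta | 15.0 | 39.8 | 60.4 |
| theta | 30.0 | 31.5 | 67.9 |
| beta | 2.50 | 74.3 | 26.4 |
| beta | 8.00 | 48.6 | 50.5 |
| beta | 15.0 | 36.7 | 62.5 |
| beta | 20.0 | 32.0 | 67.8 |
| beta | 30.0 | 26.5 | 73.8 |
| delta | 2.50 | 74.5 | 26.3 |
| delta | 5.00 | 60.9 | 40.3 |
| delta | 8.00 | 49.5 | 50.5 |
| delta | 15.0 | 36.7 | 63.9 |
| delta | 30.0 | 26.0 | 74.0 |

(standard deviation of a reading: 0.5 percentage points)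



1. part of the electrophile that has reacted at the end, Thursday's
2. part of the electrophile that has reacted at the end, Saturday's
3. what raising the concentration of free base from its lowest to its highest value here does to the part of the electrophile that has reacted (changes below 5 percentage points count as none) (no change / it falls / it rises)

**The budget.** We take acid capture as instantaneous and make a limiting-reagent count. Each turnover uses one nucleophile and sets free one acid, which takes a free base or else a second nucleophile, and the protic impurity costs one unit too. Capacity is therefore [nucleophile] + [free base] − [protic impurity], at two units per turnover. As a part of the electrophile charged, this budget conversion is 72.5 % for Thursday's flask and 87.5 % for Saturday's.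

**Turned round.** No change needs Thursday's budget within 5 percentage points of what the time allows unchecked by acid. The theta reading at 2.50 min gives a second-order constant of 1.06 /M/min, so the unchecked conversion at 30 min is 85.9 %. Thursday's budget lies 13 points below that, and Saturday's lies above it. We therefore expect a rise, but the count is crude: the theta run reached 68.5 % against its budget of 71.6 %.

**The forecast.** It gives 69.2 % and 79 %, so it rises, holding that base “only sets where the reaction stalls”.

**The flask.** Thursday's gives 69.0 % and Saturday's 77.7 %: it rises, by 8.7 points.

    electrophile + nucleophile → acid set free + target (k = 1.10 /M/min)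
    nucleophile + protic impurity → quenched reagent (k = 11.0 /M/min)
    acid set free + free base ⇌ salt of the base, settled at all times (K = 55000 /M)
    nucleophile + acid set free ⇌ protonated nucleophile, settled at all times (K = 5200 /M)

**Budget again.** Thursday's flask ends under its budget of 72.5 %, but by 300 min it reaches 78.7 %, with 0.0143 M of acid set free. A neighbouring flask, like Thursday's but charged with 0.053 M of nucleophile, has a budget of 36.6 %. At 30 min it gives 35.6 %, with 3.6 % of its nucleophile left.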